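- Count half-lives of the gap between the two products.

all flasks: left-handed substrate 20 mM; right-handed substrate 20 mM
- alpha: reagent 40 mM; free catalyst 1 mM; racemization catalyst 0.097 mM; run made earlier
- delta: reagent 40 mM; free catalyst 1 mM; racemization catalyst 0.48 mM; run made earlier
- Friday's: reagent 40.0 mM; free catalyst 1.0 mM; racemization catalyst 0.34 mM; time 20 h
- Wednesday's: reagent 40.0 mM; free catalyst 1.0 mM; racemization catalyst 0.080 mM; time 20 h

| run | time / h | left-handed product / % | right-handed product / % |
|---|---|---|---|
| alpha | 0.833 | 8.1 | 1.1 |
| alpha | 2.00 | 12.2 | 2.9 |
| alpha | 4.00 | 12.5 | 2.1 |
| alpha | 6.00 | 13.5 | 6.2 |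
| alpha | 8.00 | 10.9 | 6.1 |
| alpha | 12.0 | 9.6 | 8.1 |
| alpha | 15.0 | 9.7 | 9.9 |
| delta | 0.833 | 7.5 | 0 |
| delta | 2.00 | 12.7 | 2.1 |
| delta | 4.00 | 13.4 | 3.4 |
| delta | 6.00 | 13.2 | 7.3 |
| delta | 8.00 | 11.8 | 6.7 |
| delta | 12.0 | 12.0 | 7.9 |
| delta | 15.0 | 10.8 | 10.6 |

(each reading ± 1 percentage point)

- free catalyst is single-handed; left-handed substrate and right-handed substrate are mirror images of each other, charged as a racemate, each of them at the stated concentration
- an excess is below zero if the other one leads

- which one finishes higher in excess of left-handed product over right-handed product in the product ("neither" within 2 percentage points) (Friday's / Wednesday's / neither)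
- excess of left-handed product over right-handed product in the product at the end, Friday's
- excess of left-handed product over right-handed product in the product at the end, Wednesday's

- I called D the left-handed product minus the right-handed product, in points of the charge.
- First instants: at 0.833 h the alpha run held 8.1% of left-handed product and 1.1% of right-handed product, more of the first, and D was opening.
- Middle: at 6.00 h the alpha and delta totals averaged 20.1%. At 13.5 h they averaged 19.6%. The readings of the alpha and delta runs showed a flat total, with 80.4% of the substrates unused.
- End: in the readings of the alpha and delta runs, D went on falling while the total stood still within the scatter. I took this as one product turning into the other.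
- Alpha and delta differed in racemization catalyst by a factor of 4.95, yet I saw no difference in D beyond the scatter. I pooled them.
- Pooled D was 8.4 percentage points at 5.00 h and 1.4 points at 13.5 h. That gave τ = 3.29 h as a reading.
- I named τ the fade half-life: the time in which D halves while the total stays flat.
- From 13.5 h to 20 h lay 1.98 half-lives. That put my estimate of D at 0.36 points, which on the flat total meant an estimated excess of 1.81% for both Wednesday's and Friday's.
- The forecast stood a little higher than my reckoning: neither, with 3% (−3% to 9%) for Friday's and 2% (−4% to 8%) for Wednesday's. Its words were “Friday's and Wednesday's should therefore match, both near-racemic.”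
- The flasks gave neither: 2.88% for Friday's and 2.86% for Wednesday's, well inside the margin.

    left-handed product ⇌ right-handed product (k = 0.00160 min⁻¹)
    reagent + free catalyst + left-handed substrate → free catalyst + left-handed product (k = 130 M⁻² min⁻¹)
    reagent + free catalyst + right-handed substrate → free catalyst + right-handed product (k = 1.20 M⁻² min⁻¹)
    left-handed substrate + racemization catalyst ⇌ right-handed substrate + racemization catalyst, rate k4*[racemization catalyst]*[left-handed substrate] forward; the back reaction follows from the equilibrium constant (k = 30.0 M⁻¹ min⁻¹)
    free catalyst → spent catalyst (k = 0.0110 min⁻¹)

- In Friday's flask, half of the left-handed coupling up to 20 h was done by 0.900 h, while the half-life of left-handed product by the forward turning alone, taken at 0.900 h, was 7.2 h. In Friday's flask the lead was made early under kinetic control and then faded, and the turning of the substrates made no difference to the excess.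
- Friday's D of 3.6 points at 10.0 h, carried 3.04 half-lives, gives 0.44 points. The flask held 0.54 points.
- Friday's flask read at 12 h lies 0.608 half-lives past that point. τ gives D = 2.4 points, an excess of 12.8%. The computed excess was 13.3%.

The earlier runs and the new flask were computed for substances that don't exist, and the scatter is random.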